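**Retrosynthetic overview**
1. Pieces: erucyl alcohol 1, used as bromide 2, supplies side-chain carbons C2'–C23' with the Z-alkene; 4,4-dimethoxybutan-2-one 3 and propane-1,3-dithiol 4 give bis-dithiane 5 (C4, C5, C6 and the methyl group, both carbonyls masked); (S)-epichlorohydrin 6 supplies C1', C2, C3 and the stereocentre.
2. Key disconnection C3–C4: the carbonyl carbon C4 is used as a carbanion, lithiated bis-dithiane 7 (a masked acetoacetyl anion), and joined to the electrophilic epoxide CH2 of 6; chloro alkoxide 8 then closes to epoxide 9.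
3. Second disconnection C1'–C2': Grignard reagent 10 (from 2) opens 9 in the same flask to give alcohol 11; the C–O bond of the stereocentre is never touched.
4. Ring formation (the only ring, made last): unmasking 11 gives hydroxy diketone 12, whose C2–OH adds to the C6 carbonyl (O1–C6 bond) and loses water to give dihydropyranone 13.

Assumption: the target is (2R)-6-methyl-2-[(14Z)-tricos-14-en-1-yl]-2,3-dihydro-4H-pyran-4-one (ring O1, C2–C6; side chain C1'–C23'), and commercial erucyl alcohol of high Z purity is the source of the alkene.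

**Route**

Step 1
Reactants: 1 erucyl alcohol [(13Z)-docos-13-en-1-ol]
Product: 2 erucyl bromide [(13Z)-1-bromodocos-13-ene]
Conditions: CBr4 (1.2 equiv), PPh3 (1.25 equiv), CH2Cl2, 0 °C → rt, 1 h
Reagents that add atoms: tetrabromomethane, BrC(Br)(Br)Br
Why: Appel reaction, in which bromide displaces the primary alkoxyphosphonium group (SN2) under neutral conditions that leave the remote Z-alkene untouched; no stereocentre is involved.

Step 2
Reactants: 3 4,4-dimethoxybutan-2-one; 4 propane-1,3-dithiol (2.2 equiv)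
Product: 5 2-(1,3-dithian-2-ylmethyl)-2-methyl-1,3-dithiane
Conditions: BF3·OEt2 (0.3 equiv), CH2Cl2, 0 °C → rt, 16 h
Reagents that add atoms: none
Why: Lewis-acid thioacetalisation converts both the dimethyl acetal and the ketone into 1,3-dithianes, giving a doubly masked acetoacetaldehyde whose only acidic C–H is the dithiane C2–H that becomes C4.

Step 3
Reactants: 5 2-(1,3-dithian-2-ylmethyl)-2-methyl-1,3-dithiane; 6 (S)-epichlorohydrin [(2S)-2-(chloromethyl)oxirane]; 2 erucyl bromide
Product: 11 (2R,16Z)-1-{2-[(2-methyl-1,3-dithian-2-yl)methyl]-1,3-dithian-2-yl}pentacos-16-en-2-ol, via lithio bis-dithiane 7 (not isolated), via chloro alkoxide 8 (not isolated), via epoxide 9 (not isolated), via erucylmagnesium bromide 10 (not isolated)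
Conditions: n-BuLi (1.05 equiv), THF, −30 °C, 3 h; 6 (1.0 equiv), −78 °C → rt, 3 h; then CuI (10 mol %), 10 (1.5 equiv, from 2 + Mg, THF, 45 °C), −30 → 0 °C, 2 h; H2O
Reagents that add atoms: none
Why: Corey–Seebach umpolung run as a one-flask epichlorohydrin linchpin coupling, in which carbanion 7 (acyl anion equivalent for C4) opens 6 at the epoxide CH2 (SN2), alkoxide 8 closes by intramolecular Williamson displacement of chloride to epoxide 9, and CuI-catalysed Grignard opening at the new terminal CH2 attaches the chain; no bond to the stereocentre is broken, so (S)-6 is carried into (R)-11 (the descriptor changes only through the CIP priorities).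

Step 4
Reactants: 11 (2R,16Z)-1-{2-[(2-methyl-1,3-dithian-2-yl)methyl]-1,3-dithian-2-yl}pentacos-16-en-2-ol
Product: 13 (2R)-6-methyl-2-[(14Z)-tricos-14-en-1-yl]-2,3-dihydro-4H-pyran-4-one, via hydroxy diketone 12 (not isolated)
Conditions: PhI(OCOCF3)2 (3.0 equiv), MeCN/THF/H2O (5:4:1), 0 °C, 20 min; then TFA (5 equiv), rt, 3 h
Reagents that add atoms: water, O
Why: Oxidative dethioacetalisation with the trivalent iodine reagent (Stork–Zhao conditions) frees diketone 12 within minutes, faster than attack on the isolated alkene, and acid-catalysed cyclodehydration (hemiketalisation of the C2–OH onto C6, then loss of water to the vinylogous ester) closes the ring without touching C2, so (R) is retained.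

**Compound list**
1 | erucyl alcohol, (13Z)-docos-13-en-1-ol | CCCCCCCC/C=C\CCCCCCCCCCCCO | starting material
2 | erucyl bromide, (13Z)-1-bromodocos-13-ene | CCCCCCCC/C=C\CCCCCCCCCCCCBr | intermediate
3 | 4,4-dimethoxybutan-2-one | CC(=O)CC(OC)OC | starting material
4 | propane-1,3-dithiol | SCCCS | starting material
5 | 2-(1,3-dithian-2-ylmethyl)-2-methyl-1,3-dithiane | CC1(CC2SCCCS2)SCCCS1 | intermediate
6 | (S)-epichlorohydrin, (2S)-2-(chloromethyl)oxirane | ClC[C@@H]1CO1 | starting material
7 | 2-lithio-2-[(2-methyl-1,3-dithian-2-yl)methyl]-1,3-dithiane | [Li]C1(CC2(C)SCCCS2)SCCCS1 | intermediate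
8 | lithium (2S)-1-chloro-3-{2-[(2-methyl-1,3-dithian-2-yl)methyl]-1,3-dithian-2-yl}propan-2-olate | ClC[C@@H](O[Li])CC1(CC2(C)SCCCS2)SCCCS1 | intermediate
9 | 2-[(2-methyl-1,3-dithian-2-yl)methyl]-2-{[(2S)-oxiran-2-yl]methyl}-1,3-dithiane | CC1(CC2(C[C@H]3CO3)SCCCS2)SCCCS1 | intermediate
10 | (13Z)-docos-13-en-1-ylmagnesium bromide | CCCCCCCC/C=C\CCCCCCCCCCCC[Mg]Br | intermediate
11 | (2R,16Z)-1-{2-[(2-methyl-1,3-dithian-2-yl)methyl]-1,3-dithian-2-yl}pentacos-16-en-2-ol | CCCCCCCC/C=C\CCCCCCCCCCCCC[C@@H](O)CC1(CC2(C)SCCCS2)SCCCS1 | intermediate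
12 | (6R,20Z)-6-hydroxynonacos-20-ene-2,4-dione | CCCCCCCC/C=C\CCCCCCCCCCCCC[C@@H](O)CC(=O)CC(C)=O | intermediate
13 | (2R)-6-methyl-2-[(14Z)-tricos-14-en-1-yl]-2,3-dihydro-4H-pyran-4-one | CCCCCCCC/C=C\CCCCCCCCCCCCC[C@@H]1CC(=O)C=C(C)O1 | target

**Totals and risks**
Total step count: 4. Longest linear sequence: 3 steps (steps 1, 3, 4 from 1; equally steps 2, 3, 4 from 3).

Most likely to fail, in order:

Step 3. Two things can go wrong. Direct SN2 attack of 7 at CH2Cl instead of the epoxide would give the enantiomer of 9 and lower the optical purity of 11 (check by Mosher ester). The in-flask epoxide may also open unclean in the presence of the magnesium salts. The fallback reverses the order of the two bond formations and isolates the epoxide. It sets out from 2: its Grignard reagent 10 opens commercial (R)-epichlorohydrin at the epoxide CH2 (CuI 10 mol %, THF, −30 °C) to give (2R,16Z)-1-chloropentacos-16-en-2-ol F1. Powdered NaOH in Et2O closes this to (2R)-2-[(14Z)-tricos-14-en-1-yl]oxirane F2, which is purified and then opened at its CH2 by 7 (from 5, n-BuLi, THF, −30 °C → rt). After a water quench the route is rejoined at 11.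

Step 4. The oxidant may attack the enolisable diketone 12 or the Z-alkene while the second dithiane is still being cleaved. The fallback masks C6 as an O,O-ketal, so only one thioacetal has to be cleaved and the diketone is never exposed to the oxidant. It sets out from 3:
- With one equivalent of 4 (BF3·OEt2, CH2Cl2, −20 °C) only the acetal exchanges, giving 1-(1,3-dithian-2-yl)propan-2-one F3.
- Ethylene glycol and p-TsOH (benzene, Dean–Stark) give 2-[(2-methyl-1,3-dioxolan-2-yl)methyl]-1,3-dithiane F4.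
- n-BuLi gives 2-lithio-2-[(2-methyl-1,3-dioxolan-2-yl)methyl]-1,3-dithiane F5, which is taken through the protocol of step 3. With 6 it gives lithium (2S)-1-chloro-3-{2-[(2-methyl-1,3-dioxolan-2-yl)methyl]-1,3-dithian-2-yl}propan-2-olate F6, which closes to 2-[(2-methyl-1,3-dioxolan-2-yl)methyl]-2-{[(2S)-oxiran-2-yl]methyl}-1,3-dithiane F7. Opening with 10 and CuI gives (2R,16Z)-1-{2-[(2-methyl-1,3-dioxolan-2-yl)methyl]-1,3-dithian-2-yl}pentacos-16-en-2-ol F8.
- PhI(OCOCF3)2 (1.5 equiv) in NaHCO3-buffered aqueous MeCN frees only the C4 ketone, giving (4R,18Z)-4-hydroxy-1-(2-methyl-1,3-dioxolan-2-yl)heptacos-18-en-2-one F9.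
- Aqueous TFA removes the dioxolane and cyclodehydrates, rejoining the route at 13.

Step 2. The β-keto acetal 3 can self-condense under acid, or the ketone may thioketalise incompletely. The fallback builds 5 by C-alkylation instead of double exchange. It sets out from 4, which is condensed with acetaldehyde (BF3·OEt2, CH2Cl2) to 2-methyl-1,3-dithiane F10 (also an article of commerce). n-BuLi (THF, −20 °C) gives 2-lithio-2-methyl-1,3-dithiane F11, which is alkylated with bromoacetaldehyde diethyl acetal to 2-(2,2-diethoxyethyl)-2-methyl-1,3-dithiane F12. Acetal-to-dithiane exchange with a further equivalent of 4 (BF3·OEt2, CH2Cl2, 0 °C) rejoins the route at 5.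

**Further compounds**
F1 | step 3 | (2R,16Z)-1-chloropentacos-16-en-2-ol | CCCCCCCC/C=C\CCCCCCCCCCCCC[C@@H](O)CCl
F2 | step 3 | (2R)-2-[(14Z)-tricos-14-en-1-yl]oxirane | CCCCCCCC/C=C\CCCCCCCCCCCCC[C@@H]1CO1
F3 | step 4 | 1-(1,3-dithian-2-yl)propan-2-one | CC(=O)CC1SCCCS1
F4 | step 4 | 2-[(2-methyl-1,3-dioxolan-2-yl)methyl]-1,3-dithiane | CC1(CC2SCCCS2)OCCO1
F5 | step 4 | 2-lithio-2-[(2-methyl-1,3-dioxolan-2-yl)methyl]-1,3-dithiane | [Li]C1(CC2(C)OCCO2)SCCCS1
F6 | step 4 | lithium (2S)-1-chloro-3-{2-[(2-methyl-1,3-dioxolan-2-yl)methyl]-1,3-dithian-2-yl}propan-2-olate | ClC[C@@H](O[Li])CC1(CC2(C)OCCO2)SCCCS1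
F7 | step 4 | 2-[(2-methyl-1,3-dioxolan-2-yl)methyl]-2-{[(2S)-oxiran-2-yl]methyl}-1,3-dithiane | CC1(CC2(C[C@H]3CO3)SCCCS2)OCCO1
F8 | step 4 | (2R,16Z)-1-{2-[(2-methyl-1,3-dioxolan-2-yl)methyl]-1,3-dithian-2-yl}pentacos-16-en-2-ol | CCCCCCCC/C=C\CCCCCCCCCCCCC[C@@H](O)CC1(CC2(C)OCCO2)SCCCS1
F9 | step 4 | (4R,18Z)-4-hydroxy-1-(2-methyl-1,3-dioxolan-2-yl)heptacos-18-en-2-one | CCCCCCCC/C=C\CCCCCCCCCCCCC[C@@H](O)CC(=O)CC1(C)OCCO1
F10 | step 2 | 2-methyl-1,3-dithiane | CC1SCCCS1
F11 | step 2 | 2-lithio-2-methyl-1,3-dithiane | [Li]C1(C)SCCCS1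
F12 | step 2 | 2-(2,2-diethoxyethyl)-2-methyl-1,3-dithiane | CCOC(CC1(C)SCCCS1)OCC
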